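The route rests on cutting the bond between lactone carbon C3, alpha to the C2 carbonyl, and the benzylic CH2 of the free-phenol guaiacyl ring (ring A). The key step exploits the trans-vicinal C3/C4 pair on the five-membered lactone ring: a lithiated 2-aryl-1,3-dithiane (masked benzylic carbon of ring B) adds 1,4 to (5R)-5-menthyloxy-2(5H)-furanone, and the resulting C2–C3 enolate is alkylated in the same flask by 4-benzyloxy-3-methoxybenzyl bromide. One operation thus forms both lactone–benzyl C–C bonds and sets C4 and C3. Dithiane and menthyloxy acetal are then removed reductively, and the threo arylglycerol ether is built on the ring B phenol by an Evans syn-glycolate aldol.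

Key step: step 4

Labels used below: lactone O1, C2 (C=O), C3, C4, C5; ring A = guaiacyl ring of the C3 benzyl group, ring B = guaiacyl ring of the C4 benzyl group, ring C = guaiacyl ring of the glycerol unit C7 (ArCHOH), C8 (CH–O–ring B), C9 (CH2OH); the target is read as (3R,4R,7R,8R), i.e. trans lactone and threo glycerol unit.

Assumption: the l-menthol-derived (5R)-5-menthyloxy-2(5H)-furanone, (S)-4-benzyl-3-(chloroacetyl)oxazolidin-2-one and 4-(benzyloxy)-3-methoxybenzyl alcohol are taken as catalogue chemicals.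

Step 1
Reactants: 1 vanillin; 2 propane-1,3-dithiol
Product: 3 2-(4-hydroxy-3-methoxyphenyl)-1,3-dithiane
Conditions: BF3·OEt2 (cat.), CH2Cl2, 0 °C → rt
Reagents that add atoms: none
Why: Lewis acid-catalysed dithioacetalisation of the aldehyde installs the Corey–Seebach acyl-anion handle on the future benzylic carbon of ring B and leaves the phenol untouched.

Step 2
Reactants: 3 2-(4-hydroxy-3-methoxyphenyl)-1,3-dithiane
Product: 4 2-[4-(tert-butyldimethylsilyloxy)-3-methoxyphenyl]-1,3-dithiane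
Conditions: TBSCl, imidazole, DMF, rt
Reagents that add atoms: tert-butyldimethylsilyl chloride, CC(C)(C)[Si](C)(C)Cl
Why: Standard phenol silylation gives an ether that should tolerate n-BuLi at low temperature and is cleaved later by hydroxide (step 6).

Step 3
Reactants: 5 4-(benzyloxy)-3-methoxybenzyl alcohol
Product: 6 4-(benzyloxy)-3-methoxybenzyl bromide
Conditions: PBr3, Et2O, 0 °C
Reagents that add atoms: phosphorus tribromide, BrP(Br)Br
Why: Bromination of the electron-rich benzylic alcohol via its phosphite ester (SN2) gives the reactive electrophile, which is used without storage.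

Step 4
Reactants: 4 2-[4-(tert-butyldimethylsilyloxy)-3-methoxyphenyl]-1,3-dithiane; 7 (5R)-5-[(1R,2S,5R)-menthyloxy]furan-2(5H)-one; 6 4-(benzyloxy)-3-methoxybenzyl bromide
Product: 10 (3R,4R,5R)-3-[4-(benzyloxy)-3-methoxybenzyl]-4-{2-[4-(tert-butyldimethylsilyloxy)-3-methoxyphenyl]-1,3-dithian-2-yl}-5-[(1R,2S,5R)-menthyloxy]dihydrofuran-2(3H)-one, via 2-lithio-1,3-dithiane 8 (not isolated), via lithium enolate 9 (not isolated)
Conditions: n-BuLi, THF, −78 °C; 7, −78 °C; then 6, DMPU, −78 → −20 °C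
Reagents that add atoms: none
Why: n-BuLi deprotonates 4 to the sulfur-stabilised carbanion 8, which adds 1,4 to butenolide 7 to give lithium enolate 9, and the C3 carbon of 9 then displaces bromide from 6 (SN2), forming the C3–CH2(ring A) bond. The closest known reaction type is the tandem Michael addition–enolate alkylation of 5-alkoxy-2(5H)-furanones with lithiated dithioacetals, a Corey–Seebach umpolung run as a three-component coupling. No ring is closed, since the lactone ring is carried in intact from 7. C4 is set by attack of 8 on the face of 7 anti to the C5 menthyloxy group, and C3 by approach of 6 to the enolate face anti to the bulky C4 dithianyl group, so the all-trans (3R,4R,5R) isomer is expected. The step needs 1,4- over 1,2-addition, which the soft, hindered 2-aryl-dithianyl anion should secure, and C-monoalkylation over proton transfer, which the reactive benzylic bromide, DMPU activation and low temperature should secure.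

Step 5
Reactants: 10 (3R,4R,5R)-3-[4-(benzyloxy)-3-methoxybenzyl]-4-{2-[4-(tert-butyldimethylsilyloxy)-3-methoxyphenyl]-1,3-dithian-2-yl}-5-[(1R,2S,5R)-menthyloxy]dihydrofuran-2(3H)-one
Product: 11 (3R,4R,5R)-3-[4-(benzyloxy)-3-methoxybenzyl]-4-[4-(tert-butyldimethylsilyloxy)-3-methoxybenzyl]-5-[(1R,2S,5R)-menthyloxy]dihydrofuran-2(3H)-one
Conditions: NiCl2·6H2O, NaBH4, MeOH/THF, 0 °C
Reagents that add atoms: none
Why: Ni2B generated in situ should hydrogenolyse the two benzylic C–S bonds (reductive desulfurisation) without touching the benzyl ether, the hindered pseudo-ester or the three ring stereocentres.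

Step 6
Reactants: 11 (3R,4R,5R)-3-[4-(benzyloxy)-3-methoxybenzyl]-4-[4-(tert-butyldimethylsilyloxy)-3-methoxybenzyl]-5-[(1R,2S,5R)-menthyloxy]dihydrofuran-2(3H)-one
Product: 13 (3R,4R)-3-[4-(benzyloxy)-3-methoxybenzyl]-4-(4-hydroxy-3-methoxybenzyl)dihydrofuran-2(3H)-one, via hydroxy acid 12 (not isolated)
Conditions: NaBH4, KOH, EtOH/H2O, rt; then 2 M HCl, rt
Reagents that add atoms: none
Why: Saponification–reduction–lactonisation: hydroxide opens the pseudo-ester to the aldehyde carboxylate (losing menthol) and cleaves the aryl silyl ether, NaBH4 reduces the aldehyde at once, and acidification closes hydroxy acid 12 to the lactone, so C5 becomes CH2 while C3 and C4 keep the thermodynamically preferred trans (3R,4R) arrangement.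

Step 7
Reactants: 13 (3R,4R)-3-[4-(benzyloxy)-3-methoxybenzyl]-4-(4-hydroxy-3-methoxybenzyl)dihydrofuran-2(3H)-one; 14 (S)-4-benzyl-3-(chloroacetyl)oxazolidin-2-one
Product: 15 (S)-4-benzyl-3-{[4-({(3R,4R)-4-[4-(benzyloxy)-3-methoxybenzyl]-5-oxotetrahydrofuran-3-yl}methyl)-2-methoxyphenoxy]acetyl}oxazolidin-2-one
Conditions: K2CO3, KI (cat.), acetone, 50 °C
Reagents that add atoms: none
Why: Williamson etherification: the only free phenol (ring B) displaces the activated alpha-halide of 14 (SN2, iodide catalysis), an irreversible step that should outrun reversible attack of the phenoxide on the imide carbonyl.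

Step 8
Reactants: 15 (S)-4-benzyl-3-{[4-({(3R,4R)-4-[4-(benzyloxy)-3-methoxybenzyl]-5-oxotetrahydrofuran-3-yl}methyl)-2-methoxyphenoxy]acetyl}oxazolidin-2-one; 16 4-(benzyloxy)-3-methoxybenzaldehyde
Product: 18 (S)-4-benzyl-3-{(2S,3R)-3-[4-(benzyloxy)-3-methoxyphenyl]-2-[4-({(3R,4R)-4-[4-(benzyloxy)-3-methoxybenzyl]-5-oxotetrahydrofuran-3-yl}methyl)-2-methoxyphenoxy]-3-hydroxypropanoyl}oxazolidin-2-one, via dibutylboron Z-enolate 17 (not isolated)
Conditions: Bu2BOTf, iPr2NEt, CH2Cl2, −78 → 0 °C; 16, −78 → 0 °C; then pH 7 buffer, MeOH, H2O2, 0 °C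
Reagents that add atoms: none
Why: Evans syn-aldol reaction: soft enolisation gives Z-boron enolate 17 without enolising the lactone, and the closed Zimmerman–Traxler transition state, with the aldehyde approaching anti to the auxiliary benzyl group, sets the (2S,3R) acyl chain, which corresponds to the threo (7R,8R) unit after reduction.

Step 9
Reactants: 18 (S)-4-benzyl-3-{(2S,3R)-3-[4-(benzyloxy)-3-methoxyphenyl]-2-[4-({(3R,4R)-4-[4-(benzyloxy)-3-methoxybenzyl]-5-oxotetrahydrofuran-3-yl}methyl)-2-methoxyphenoxy]-3-hydroxypropanoyl}oxazolidin-2-one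
Product: 19 (3R,4R)-3-[4-(benzyloxy)-3-methoxybenzyl]-4-(4-{[(1R,2R)-1-[4-(benzyloxy)-3-methoxyphenyl]-1,3-dihydroxypropan-2-yl]oxy}-3-methoxybenzyl)dihydrofuran-2(3H)-one
Conditions: NaBH4, THF/H2O (4:1), 0 °C → rt
Reagents that add atoms: none
Why: Reductive cleavage of the N-acyl oxazolidinone: the activated, hydroxyl-assisted imide carbonyl should be reduced to the primary alcohol faster than the hindered 3,4-disubstituted lactone, and no stereocentre is touched (C8 changes from S to R only through the priority rules).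

Step 10
Reactants: 19 (3R,4R)-3-[4-(benzyloxy)-3-methoxybenzyl]-4-(4-{[(1R,2R)-1-[4-(benzyloxy)-3-methoxyphenyl]-1,3-dihydroxypropan-2-yl]oxy}-3-methoxybenzyl)dihydrofuran-2(3H)-one
Product: 20 (3R,4R)-4-(4-{[(1R,2R)-1,3-dihydroxy-1-(4-hydroxy-3-methoxyphenyl)propan-2-yl]oxy}-3-methoxybenzyl)-3-(4-hydroxy-3-methoxybenzyl)dihydrofuran-2(3H)-one (CNP0144301.3)
Conditions: H2 (1 atm), Pd/C, EtOAc/EtOH, rt
Reagents that add atoms: none
Why: Catalytic hydrogenolysis cleaves both aryl benzyl ethers under neutral conditions, under which the secondary benzylic alcohol at C7, the alkyl aryl ether at C8 and the lactone are expected to persist if the reaction is stopped at complete debenzylation.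

Compound list

1 | vanillin (4-hydroxy-3-methoxybenzaldehyde) | COc1cc(C=O)ccc1O | starting material
2 | propane-1,3-dithiol | SCCCS | starting material
3 | 2-(4-hydroxy-3-methoxyphenyl)-1,3-dithiane | COc1cc(C2SCCCS2)ccc1O | intermediate
4 | 2-[4-(tert-butyldimethylsilyloxy)-3-methoxyphenyl]-1,3-dithiane | COc1cc(C2SCCCS2)ccc1O[Si](C)(C)C(C)(C)C | intermediate
5 | 4-(benzyloxy)-3-methoxybenzyl alcohol | COc1cc(CO)ccc1OCc1ccccc1 | starting material
6 | 4-(benzyloxy)-3-methoxybenzyl bromide | COc1cc(CBr)ccc1OCc1ccccc1 | intermediate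
7 | (5R)-5-[(1R,2S,5R)-2-isopropyl-5-methylcyclohexyloxy]furan-2(5H)-one [(5R)-5-(l-menthyloxy)-2(5H)-furanone] | O=C1C=C[C@H](O[C@@H]2C[C@H](C)CC[C@H]2C(C)C)O1 | starting material
8 | 2-lithio-2-[4-(tert-butyldimethylsilyloxy)-3-methoxyphenyl]-1,3-dithiane (not isolated) | [Li]C1(c2ccc(O[Si](C)(C)C(C)(C)C)c(OC)c2)SCCCS1 | intermediate
9 | lithium enolate of (4R,5R)-4-{2-[4-(tert-butyldimethylsilyloxy)-3-methoxyphenyl]-1,3-dithian-2-yl}-5-[(1R,2S,5R)-menthyloxy]dihydrofuran-2(3H)-one (not isolated) | [Li]OC1=C[C@@H](C2(c3ccc(O[Si](C)(C)C(C)(C)C)c(OC)c3)SCCCS2)[C@H](O[C@@H]2C[C@H](C)CC[C@H]2C(C)C)O1 | intermediate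
10 | (3R,4R,5R)-3-[4-(benzyloxy)-3-methoxybenzyl]-4-{2-[4-(tert-butyldimethylsilyloxy)-3-methoxyphenyl]-1,3-dithian-2-yl}-5-[(1R,2S,5R)-menthyloxy]dihydrofuran-2(3H)-one | O=C1O[C@@H](O[C@@H]2C[C@H](C)CC[C@H]2C(C)C)[C@H](C2(c3ccc(O[Si](C)(C)C(C)(C)C)c(OC)c3)SCCCS2)[C@H]1Cc1ccc(OCc2ccccc2)c(OC)c1 | intermediate
11 | (3R,4R,5R)-3-[4-(benzyloxy)-3-methoxybenzyl]-4-[4-(tert-butyldimethylsilyloxy)-3-methoxybenzyl]-5-[(1R,2S,5R)-menthyloxy]dihydrofuran-2(3H)-one | O=C1O[C@@H](O[C@@H]2C[C@H](C)CC[C@H]2C(C)C)[C@H](Cc2ccc(O[Si](C)(C)C(C)(C)C)c(OC)c2)[C@H]1Cc1ccc(OCc2ccccc2)c(OC)c1 | intermediate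
12 | (2R,3R)-2-[4-(benzyloxy)-3-methoxybenzyl]-4-(4-hydroxy-3-methoxyphenyl)-3-(hydroxymethyl)butanoic acid (not isolated) | COc1cc(C[C@@H](C(=O)O)[C@H](CO)Cc2ccc(O)c(OC)c2)ccc1OCc1ccccc1 | intermediate
13 | (3R,4R)-3-[4-(benzyloxy)-3-methoxybenzyl]-4-(4-hydroxy-3-methoxybenzyl)dihydrofuran-2(3H)-one | COc1cc(C[C@H]2C(=O)OC[C@@H]2Cc2ccc(O)c(OC)c2)ccc1OCc1ccccc1 | intermediate
14 | (S)-4-benzyl-3-(chloroacetyl)oxazolidin-2-one | O=C1OC[C@H](Cc2ccccc2)N1C(=O)CCl | starting material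
15 | (S)-4-benzyl-3-{[4-({(3R,4R)-4-[4-(benzyloxy)-3-methoxybenzyl]-5-oxotetrahydrofuran-3-yl}methyl)-2-methoxyphenoxy]acetyl}oxazolidin-2-one | COc1cc(C[C@H]2C(=O)OC[C@@H]2Cc2ccc(OCC(=O)N3C(=O)OC[C@@H]3Cc3ccccc3)c(OC)c2)ccc1OCc1ccccc1 | intermediate
16 | 4-(benzyloxy)-3-methoxybenzaldehyde | COc1cc(C=O)ccc1OCc1ccccc1 | starting material
17 | dibutylboron Z-enolate of 15 (not isolated) | COc1cc(C[C@H]2C(=O)OC[C@@H]2Cc2ccc(O/C=C(\OB(CCCC)CCCC)N3C(=O)OC[C@@H]3Cc3ccccc3)c(OC)c2)ccc1OCc1ccccc1 | intermediate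
18 | (S)-4-benzyl-3-{(2S,3R)-3-[4-(benzyloxy)-3-methoxyphenyl]-2-[4-({(3R,4R)-4-[4-(benzyloxy)-3-methoxybenzyl]-5-oxotetrahydrofuran-3-yl}methyl)-2-methoxyphenoxy]-3-hydroxypropanoyl}oxazolidin-2-one | COc1cc(C[C@H]2C(=O)OC[C@@H]2Cc2ccc(O[C@H](C(=O)N3C(=O)OC[C@@H]3Cc3ccccc3)[C@H](O)c3ccc(OCc4ccccc4)c(OC)c3)c(OC)c2)ccc1OCc1ccccc1 | intermediate
19 | (3R,4R)-3-[4-(benzyloxy)-3-methoxybenzyl]-4-(4-{[(1R,2R)-1-[4-(benzyloxy)-3-methoxyphenyl]-1,3-dihydroxypropan-2-yl]oxy}-3-methoxybenzyl)dihydrofuran-2(3H)-one | COc1cc(C[C@H]2C(=O)OC[C@@H]2Cc2ccc(O[C@H](CO)[C@H](O)c3ccc(OCc4ccccc4)c(OC)c3)c(OC)c2)ccc1OCc1ccccc1 | intermediate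
20 | (3R,4R)-4-(4-{[(1R,2R)-1,3-dihydroxy-1-(4-hydroxy-3-methoxyphenyl)propan-2-yl]oxy}-3-methoxybenzyl)-3-(4-hydroxy-3-methoxybenzyl)dihydrofuran-2(3H)-one | COc1cc(C[C@H]2C(=O)OC[C@@H]2Cc2ccc(O[C@H](CO)[C@H](O)c3ccc(O)c(OC)c3)c(OC)c2)ccc1O | target

Total step count: 10 steps.
Longest linear sequence: 9 steps (steps 1, 2, 4, 5, 6, 7, 8, 9, 10, from vanillin); step 3 is a one-step side branch.

Steps most likely to fail

Step 4. The enolate 9 is flanked by the quaternary dithianyl carbon, so C-alkylation may be slow enough for proton transfer or retro-Michael fragmentation to erode conversion, and n-BuLi may attack the silyl ether if deprotonation is sluggish. Fallback: the two bond formations are separated. Starting from 4 and 7, the same conjugate addition is quenched with NH4Cl to give the Michael adduct (4R,5R)-4-{2-[4-(tert-butyldimethylsilyloxy)-3-methoxyphenyl]-1,3-dithian-2-yl}-5-[(1R,2S,5R)-menthyloxy]dihydrofuran-2(3H)-one F1. Desulfurisation with NiCl2·6H2O/NaBH4 then gives (4R,5R)-4-[4-(tert-butyldimethylsilyloxy)-3-methoxybenzyl]-5-[(1R,2S,5R)-menthyloxy]dihydrofuran-2(3H)-one F2. Its unhindered lithium enolate (LiN(iPr)2, THF, −78 °C) is alkylated with 6 anti to the C4 benzyl group, which forms the same C3–CH2 bond and returns to the route at 11.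

Step 7. Acyl transfer from the imide to the phenoxide (loss of the auxiliary) or base-induced decomposition of the alpha-halo imide may compete with the SN2 displacement. Fallback: starting from 13, the phenol is alkylated with tert-butyl bromoacetate (K2CO3, acetone) to give tert-butyl [4-({(3R,4R)-4-[4-(benzyloxy)-3-methoxybenzyl]-5-oxotetrahydrofuran-3-yl}methyl)-2-methoxyphenoxy]acetate F3. The ester is cleaved with CF3CO2H in CH2Cl2 to [4-({(3R,4R)-4-[4-(benzyloxy)-3-methoxybenzyl]-5-oxotetrahydrofuran-3-yl}methyl)-2-methoxyphenoxy]acetic acid F4. F4 is activated as its pivaloyl mixed anhydride (PivCl, Et3N, THF, −20 °C) and coupled with (S)-4-benzyloxazolidin-2-one in the presence of LiCl, which returns to the route at 15.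

Step 9. Hydride may also attack the lactone carbonyl, or the basic medium may trigger retro-aldol cleavage of the beta-hydroxy imide before reduction. Fallback: starting from 18, the auxiliary is removed hydrolytically with LiOH/H2O2 (THF/H2O, 0 °C). Acidification re-closes any opened lactone and gives (2S,3R)-3-[4-(benzyloxy)-3-methoxyphenyl]-2-[4-({(3R,4R)-4-[4-(benzyloxy)-3-methoxybenzyl]-5-oxotetrahydrofuran-3-yl}methyl)-2-methoxyphenoxy]-3-hydroxypropanoic acid F5. BH3·SMe2 in THF at 0 °C then reduces the free carboxylic acid in preference to the lactone, which returns to the route at 19.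

Further compounds

F1 | step 4 | (4R,5R)-4-{2-[4-(tert-butyldimethylsilyloxy)-3-methoxyphenyl]-1,3-dithian-2-yl}-5-[(1R,2S,5R)-menthyloxy]dihydrofuran-2(3H)-one | O=C1C[C@@H](C2(c3ccc(O[Si](C)(C)C(C)(C)C)c(OC)c3)SCCCS2)[C@H](O[C@@H]2C[C@H](C)CC[C@H]2C(C)C)O1
F2 | step 4 | (4R,5R)-4-[4-(tert-butyldimethylsilyloxy)-3-methoxybenzyl]-5-[(1R,2S,5R)-menthyloxy]dihydrofuran-2(3H)-one | O=C1C[C@@H](Cc2ccc(O[Si](C)(C)C(C)(C)C)c(OC)c2)[C@H](O[C@@H]2C[C@H](C)CC[C@H]2C(C)C)O1
F3 | step 7 | tert-butyl [4-({(3R,4R)-4-[4-(benzyloxy)-3-methoxybenzyl]-5-oxotetrahydrofuran-3-yl}methyl)-2-methoxyphenoxy]acetate | COc1cc(C[C@H]2C(=O)OC[C@@H]2Cc2ccc(OCC(=O)OC(C)(C)C)c(OC)c2)ccc1OCc1ccccc1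
F4 | step 7 | [4-({(3R,4R)-4-[4-(benzyloxy)-3-methoxybenzyl]-5-oxotetrahydrofuran-3-yl}methyl)-2-methoxyphenoxy]acetic acid | COc1cc(C[C@H]2C(=O)OC[C@@H]2Cc2ccc(OCC(=O)O)c(OC)c2)ccc1OCc1ccccc1
F5 | step 9 | (2S,3R)-3-[4-(benzyloxy)-3-methoxyphenyl]-2-[4-({(3R,4R)-4-[4-(benzyloxy)-3-methoxybenzyl]-5-oxotetrahydrofuran-3-yl}methyl)-2-methoxyphenoxy]-3-hydroxypropanoic acid | COc1cc(C[C@H]2C(=O)OC[C@@H]2Cc2ccc(O[C@H](C(=O)O)[C@H](O)c3ccc(OCc4ccccc4)c(OC)c3)c(OC)c2)ccc1OCc1ccccc1
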